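The spring flask held less left-handed product at 30.0 min than at 8.00 min, so product of one hand was turning into product of the other (product racemization).

the same everywhere: racemization catalyst 50 mM

|  | left-handed substrate | right-handed substrate | reagent | remark | time |
|---|---|---|---|---|---|
| dawn | 0.50 M | 0.50 M | 1 M | the very flask that is asked about, followed so far |  |
| spring | 1 M | 1 M | 1 M | run made earlier |  |
| flask | 0.50 M | 0.50 M | 1.00 M |  | 30 min |

| run | time / min | left-handed product / % | right-handed product / % |
|---|---|---|---|
| dawn | 0.833 | 15.1 | 1.9 |
| dawn | 2.00 | 27.6 | 1.8 |
| dawn | 4.00 | 33.8 | 4.5 |
| dawn | 6.00 | 36.0 | 9.2 |
| spring | 8.00 | 31.1 | 10.0 |
| spring | 15.0 | 28.8 | 17.7 |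
| spring | 25.0 | 26.0 | 20.2 |
| spring | 30.0 | 25.9 | 24.5 |

(scatter of a reading: 1 percentage point)

- left-handed product and right-handed product together, in percent of the left-handed substrate and right-handed substrate charged together, at 30 min
- excess of left-handed product over right-handed product in the product at 30 min
- whether the exchange between left-handed substrate and right-handed substrate keeps pace with the reaction: how far the product's excess at 30 min gets from its value without exchange to its value with instant exchange (above 80 % keeps pace, below 20 % hardly takes part, else lags behind)

- reagent is single-handed; left-handed substrate and right-handed substrate are mirror images of each other, charged as a racemate, each of them at the stated concentration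
- an excess is the difference of the two amounts in percent of their sum
- an excess is below zero if the other one leads
- the handed part of reagent does not stay in what it makes, so the products of the two hands are mirror images too

1. I asked for the end state first. The products are mirror images, so their equilibrium has [left-handed product] equal to [right-handed product], and the excess heads for zero.

2. Then I asked how fast. I called the lead the left-handed product minus the right-handed product, in percent of the charge. Its memory time, the first-order time constant in which the lead falls by a factor e, I read from the spring run. The lead went from 21 percentage points to 11 points between 8.00 min and 15.0 min, which gave 10.9 min.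

3. The dawn flask showed a lead of 27 points at 6.00 min. Its total was 45.2 %, and I counted what was missing up to the left-handed half of the charge as lead still to come, which made 32 points.

4. Decay from 6.00 min to 30 min left 3.5 points. I took the total as at least the left-handed half, so the excess came to at most about 6.99 %.

5. The weak link was the memory time, taken from one pair of readings. The pair from 8.00 min to 30.0 min gave a shorter 8.11 min, though its last lead is about the size of the scatter. With it the excess came to 3.28 %, so I committed to a value between these two. For the pace I had no reckoning of my own.

The forecast said 63 %, 2 % and hardly takes part, with the words “So exchange is negligible”. Its excess lay below my range.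

The flask gave 59.7 % and 3.83 %, and the exchange lags behind, getting 26 % of the way.

    reagent + left-handed substrate → left-handed product (k = 0.00814 /M/s)
    reagent + right-handed substrate → right-handed product (k = 1.60 × 10⁻⁴ /M/s)
    left-handed substrate + racemization catalyst ⇌ right-handed substrate + racemization catalyst, rate k3*[racemization catalyst]*[left-handed substrate] forward; the back reaction follows from the equilibrium constant (k = 0.00131 /M/s)
    racemization catalyst → spent catalyst (k = 1.63 × 10⁻⁴ /s)
    left-handed product ⇌ right-handed product (k = 9.26 × 10⁻⁴ /s)

At 15.0 min the flask held 33.4 % left-handed against 21.1 % right-handed product. Reckoned with my reading of the memory time, 10.9 min, that lead came down to 3.1 points by 30 min; the flask's lead then was 2.3 points. For the neighbour charged with 2.5 M of reagent, the same reading reckoned 11.1 % of any lead from 6.00 min still standing at 30 min, and that neighbour ended at −2.58 %, with 37.7 % right-handed against 35.8 % left-handed product.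

(The runs come from a simulation with made-up constants.)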